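## Retrosynthetic overview

- Target 12 (ring numbering: C1 carbonyl, C2=C3, C4 tertiary carbinol, C5 CH2, C6 secondary carbinol) ⇐ ketal hydrolysis of diol ketal 11 ⇐ C–Si to C–OH oxidation of the bridged oxasilolane 10.
- 10 ⇐ tethered, rhodium-catalysed addition of Si–H across C5=C6 of the achiral dienyl hydrosilyl ether 9. This forms C6–Si and C5–H and closes the oxasilolane C4–O–Si–C6–C5, the only ring made in the route (the carbocycle is bought as 6).
- 9 ⇐ O-silylation of 8 ⇐ 1,2-addition of chain Grignard reagent 7 to quinone monoketal 6; chain bromide 5 ⇐ Z-selective Wittig reaction of ylide 4 with bromo aldehyde 2.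
- Feature on which the plan rests: the six-membered ring is a 4-alkyl para-quinol in which one of two enantiotopic ring alkenes (C5=C6) has taken up hydrogen at C5 and oxygen at C6, the C6 oxygen lying cis to the C4 oxygen across the C5 methylene, so that a two-atom O–Si link from C4 can deliver it.
- C1 is carried as a dimethyl ketal, not as a protected carbinol: both sp3 ring carbons of 9 are then quaternary (no C1–H for β-hydride elimination or aromatisation), 9 is one achiral compound without C1 epimers, and it is reached in four steps.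

Key step: step 5

Assumption: the sense of induction of BINAP on this new substrate class cannot be predicted with confidence; the route is written with the BINAP enantiomer that delivers (1S,5R)-10, and the first run shows which one that is.

## Route

Step 1
Reactants: 1 10-bromodecan-1-ol
Product: 2 10-bromodecanal
Conditions: TEMPO (0.1 equiv), PhI(OAc)2 (1.1 equiv), CH2Cl2, 25 °C
Reagents that add atoms: none
Why: Oxoammonium-mediated oxidation of a primary alcohol (TEMPO with PhI(OAc)2 as terminal oxidant) should stop at the aldehyde and leave the primary bromide untouched.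

Step 2
Reactants: 2 10-bromodecanal; 3 heptyltriphenylphosphonium bromide
Product: 5 (Z)-17-bromoheptadec-7-ene, via heptylidenetriphenylphosphorane 4 (not isolated)
Conditions: NaN(SiMe3)2 (1.0 equiv), THF, −78 °C; then 2, −78 → 0 °C
Reagents that add atoms: none
Why: Wittig olefination with a non-stabilised ylide under lithium-free conditions should give the Z alkene by kinetic control through the cis oxaphosphetane; at −78 °C carbonyl addition should outrun alkylation at the primary bromide, and residual E isomer can be removed on AgNO3-impregnated silica gel.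

Step 3
Reactants: 5 (Z)-17-bromoheptadec-7-ene; 6 4,4-dimethoxycyclohexa-2,5-dien-1-one
Product: 8 1-[(Z)-heptadec-10-enyl]-4,4-dimethoxycyclohexa-2,5-dien-1-ol, via (Z)-heptadec-10-enylmagnesium bromide 7 (not isolated)
Conditions: Mg turnings, THF, 40 °C; then added to 6 (1.3 equiv), THF, −78 °C; H2O quench
Reagents that add atoms: none
Why: Grignard 1,2-addition to the carbonyl of a quinone monoketal is the standard entry to para-quinol ketals; low temperature and inverse addition should suppress conjugate addition, and the neutral quench keeps the ketal and the bis-allylic tertiary alcohol intact.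

Step 4
Reactants: 8 1-[(Z)-heptadec-10-enyl]-4,4-dimethoxycyclohexa-2,5-dien-1-ol
Product: 9 {1-[(Z)-heptadec-10-enyl]-4,4-dimethoxycyclohexa-2,5-dien-1-yl}oxy(dimethyl)silane (the Si–H dimethylsilyl ether of 8; achiral)
Conditions: Me2SiHCl (1.5 equiv), Et3N (2 equiv), DMAP (0.05 equiv), CH2Cl2, 0 → 25 °C
Reagents that add atoms: chlorodimethylsilane C[SiH](C)Cl
Why: O-silylation of a tertiary alcohol with a small chlorohydrosilane and an amine base is routine; the basic medium protects the ketal, and the moisture-sensitive Si–H ether is taken on after filtration through Et3N-deactivated silica gel.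

Step 5
Reactants: 9 {1-[(Z)-heptadec-10-enyl]-4,4-dimethoxycyclohexa-2,5-dien-1-yl}oxy(dimethyl)silane
Product: 10 (1S,5R)-5-[(Z)-heptadec-10-enyl]-2,2-dimethoxy-7,7-dimethyl-6-oxa-7-silabicyclo[3.2.1]oct-3-ene (oxasilolane bridging the C4 oxygen and C6 of the carbocycle)
Conditions: [Rh(cod)2]BF4 (3 mol%), BINAP (3.3 mol%, the enantiomer that delivers (1S,5R)-10), catalyst pre-activated with H2 then purged with Ar, acetone, 0.02 M, 25 °C
Reagents that add atoms: none
Why: Proposed new method: the cationic monovalent rhodium–BINAP fragment should add oxidatively across the Si–H bond of 9 to give a trivalent rhodium silyl hydride that the O–Si link keeps above one ring face; one ring alkene then inserts (H to C5, rhodium to C6) and C6–Si reductive elimination releases 10 and monovalent rhodium. The closest known reaction types are the rhodium–diphosphine-catalysed 5-endo intramolecular hydrosilylation of acyclic allylic hydrosilyl ethers and its enantioselective use to desymmetrise dialkenyl carbinols; a ring alkene as acceptor and a bridged 6-oxa-7-silabicyclo[3.2.1]octene as product have not been shown. The single ring formed, the oxasilolane C4–O–Si–C6–C5, closes in the 5-endo-trig mode, since bonding of silicon to C5 would need a four-membered oxasiletane. C6 is forced cis to the C4 oxygen because silicon, bound to that oxygen, can only reach C6 on the same ring face, and C4 becomes a stereocentre whose configuration is decided by which of the two enantiotopic alkenes the chiral diphosphine on rhodium lets insert. The step therefore needs only enantiotopic-alkene selection (ligand control): regiochemistry and relative configuration follow from the tether length, the chain alkene cannot be reached intramolecularly, and because C1 and C4 of 9 are both quaternary a ring-bound rhodium alkyl has no β-hydrogen other than the one just delivered, which shuts off isomerisation and aromatisation.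

Step 6
Reactants: 10 (1S,5R)-5-[(Z)-heptadec-10-enyl]-2,2-dimethoxy-7,7-dimethyl-6-oxa-7-silabicyclo[3.2.1]oct-3-ene
Product: 11 (1S,3R)-3-[(Z)-heptadec-10-enyl]-6,6-dimethoxycyclohex-4-ene-1,3-diol
Conditions: 30% aq. H2O2 (10 equiv), KF (3 equiv), KHCO3 (3 equiv), THF/MeOH (1:1), 25 → 40 °C
Reagents that add atoms: hydrogen peroxide OO
Why: Tamao–Fleming oxidation: peroxide adds to the fluoride-activated, strained alkoxysilane and C6 migrates from silicon to oxygen with retention, so the new C6–OH stays cis to the C4 oxygen, which is released as the free tertiary alcohol; the buffered basic medium spares the ketal and the unactivated alkenes, and 10 is used crude because β-alkoxy silanes are acid-labile.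

Step 7
Reactants: 11 (1S,3R)-3-[(Z)-heptadec-10-enyl]-6,6-dimethoxycyclohex-4-ene-1,3-diol
Product: 12 (4R,6S)-4-[(Z)-heptadec-10-enyl]-4,6-dihydroxycyclohex-2-en-1-one
Conditions: AcOH/THF/H2O (3:1:1), 20 °C
Reagents that add atoms: water O
Why: Mild acid hydrolysis of an allylic dimethyl ketal through the allyl-stabilised oxocarbenium ion unveils the enone; C4 is quaternary and the weak acid should not enolise C6, so neither stereocentre is touched, and once the enone exists the C4 hydroxyl is γ to the carbonyl and no longer prone to ionisation.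

## Compound list

1 | 10-bromodecan-1-ol | OCCCCCCCCCCBr | starting material
2 | 10-bromodecanal | O=CCCCCCCCCCBr | intermediate
3 | heptyltriphenylphosphonium bromide | CCCCCCC[P+](c1ccccc1)(c1ccccc1)c1ccccc1.[Br-] | starting material
4 | heptylidenetriphenylphosphorane | CCCCCCC=P(c1ccccc1)(c1ccccc1)c1ccccc1 | intermediate
5 | (Z)-17-bromoheptadec-7-ene | CCCCCC/C=C\CCCCCCCCCBr | intermediate
6 | 4,4-dimethoxycyclohexa-2,5-dien-1-one | COC1(OC)C=CC(=O)C=C1 | starting material
7 | (Z)-heptadec-10-enylmagnesium bromide | CCCCCC/C=C\CCCCCCCCC[Mg]Br | intermediate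
8 | 1-[(Z)-heptadec-10-enyl]-4,4-dimethoxycyclohexa-2,5-dien-1-ol | CCCCCC/C=C\CCCCCCCCCC1(O)C=CC(OC)(OC)C=C1 | intermediate
9 | {1-[(Z)-heptadec-10-enyl]-4,4-dimethoxycyclohexa-2,5-dien-1-yl}oxy(dimethyl)silane | CCCCCC/C=C\CCCCCCCCCC1(O[SiH](C)C)C=CC(OC)(OC)C=C1 | intermediate
10 | (1S,5R)-5-[(Z)-heptadec-10-enyl]-2,2-dimethoxy-7,7-dimethyl-6-oxa-7-silabicyclo[3.2.1]oct-3-ene | CCCCCC/C=C\CCCCCCCCC[C@]1(O2)C=CC(OC)(OC)[C@@H]([Si]2(C)C)C1 | intermediate
11 | (1S,3R)-3-[(Z)-heptadec-10-enyl]-6,6-dimethoxycyclohex-4-ene-1,3-diol | CCCCCC/C=C\CCCCCCCCC[C@]1(O)C=CC(OC)(OC)[C@@H](O)C1 | intermediate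
12 | (4R,6S)-4-[(Z)-heptadec-10-enyl]-4,6-dihydroxycyclohex-2-en-1-one | CCCCCC/C=C\CCCCCCCCC[C@]1(O)C=CC(=O)[C@@H](O)C1 | target

Total step count: 7. Longest linear sequence: 7 steps (from 1 to 12).

## Steps most likely to fail

**Step 5.** The ligand may discriminate poorly between the two enantiotopic ring alkenes. Insertion of the cis-disubstituted ring alkene into the tethered silyl hydride may also be slow, so that intermolecular Si–H addition, Si–O redistribution, or Lewis-acid ionisation of the ketal followed by hydride transfer (reductive aromatisation) take over.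

Fallback, using known reactions only and no silicon tether: it sets out from 8 and comes back at 12.
- Aqueous acetic acid hydrolyses the ketal of 8 to 4-[(Z)-heptadec-10-enyl]-4-hydroxycyclohexa-2,5-dien-1-one F1.
- Et3SiOTf/2,6-lutidine caps the tertiary alcohol as 4-[(Z)-heptadec-10-enyl]-4-(triethylsilyloxy)cyclohexa-2,5-dien-1-one F2.
- A copper hydride catalyst bearing a chiral bisphosphine (Cu(OAc)2, DTBM-SEGPHOS of the appropriate hand, (EtO)2MeSiH, toluene) reduces one of the two enantiotopic enone alkenes in a desymmetrising conjugate reduction. This sets C4 and gives (R)-4-[(Z)-heptadec-10-enyl]-4-(triethylsilyloxy)cyclohex-2-en-1-one F3.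
- Kinetic deprotonation at C6 with KN(SiMe3)2 at −78 °C and oxidation of the cross-conjugated enolate with 2-(phenylsulfonyl)-3-phenyloxaziridine should introduce the hydroxyl mainly anti to the silyloxy group, giving (4R,6R)-4-[(Z)-heptadec-10-enyl]-6-hydroxy-4-(triethylsilyloxy)cyclohex-2-en-1-one F4.
- Mitsunobu inversion with chloroacetic acid (PPh3, DIAD) converts it into the cis ester (4R,6S)-6-(chloroacetoxy)-4-[(Z)-heptadec-10-enyl]-4-(triethylsilyloxy)cyclohex-2-en-1-one F5.
- K2CO3 in MeOH at 0 °C cleaves the ester to (4R,6S)-4-[(Z)-heptadec-10-enyl]-6-hydroxy-4-(triethylsilyloxy)cyclohex-2-en-1-one F6, and HF·pyridine removes the silyl group to give 12.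
- Whatever share of the hydroxylation already gives the cis ketol is F6 and joins at that point.

**Step 7.** The C6 hydroxyl slows ionisation of the neighbouring ketal, so the acid may instead ionise the tertiary allylic C4–O bond of 11 or dehydrate the product towards a catechol.

Fallback, locking the diol before any acid is applied: it sets out from 11 and comes back at 12.
- t-Bu2Si(OTf)2 (1.05 equiv) and 2,6-lutidine in CH2Cl2 at −40 → 0 °C tie the cis C4 and C6 oxygens together as (1S,5R)-3,3-di-tert-butyl-5-[(Z)-heptadec-10-enyl]-8,8-dimethoxy-2,4-dioxa-3-silabicyclo[3.3.1]non-6-ene F7.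
- The ketal can then be hydrolysed with stronger aqueous acid (oxalic acid or dilute HCl in THF) to (1S,5R)-3,3-di-tert-butyl-5-[(Z)-heptadec-10-enyl]-2,4-dioxa-3-silabicyclo[3.3.1]non-6-en-8-one F8, because the C4 oxygen is held in the bridge and the C6 oxygen is masked.
- HF·pyridine buffered with pyridine in THF at 0 °C releases 12.

**Step 2.** The basic ylide may be partly consumed by attack on the primary bromide or by enolisation of 2, and any loss of Z selectivity at this point travels unchanged to 12.

Fallback, exchanging the olefination partners and installing the bromide afterwards: it sets out from 1 and comes back at 5.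
- PPh3 in MeCN at reflux converts 1 into (10-hydroxydecyl)triphenylphosphonium bromide F9.
- Two equivalents of NaN(SiMe3)2 give the oxido ylide, which is condensed with heptanal at −78 °C to (Z)-heptadec-10-en-1-ol F10. This is purified as the alcohol, where removal of E isomer on AgNO3-impregnated silica gel is easiest.
- An Appel reaction (CBr4, PPh3, CH2Cl2, 0 °C) then gives 5.

Further compounds
F1 | step 5 | 4-[(Z)-heptadec-10-enyl]-4-hydroxycyclohexa-2,5-dien-1-one | CCCCCC/C=C\CCCCCCCCCC1(O)C=CC(=O)C=C1
F2 | step 5 | 4-[(Z)-heptadec-10-enyl]-4-(triethylsilyloxy)cyclohexa-2,5-dien-1-one | CCCCCC/C=C\CCCCCCCCCC1(O[Si](CC)(CC)CC)C=CC(=O)C=C1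
F3 | step 5 | (R)-4-[(Z)-heptadec-10-enyl]-4-(triethylsilyloxy)cyclohex-2-en-1-one | CCCCCC/C=C\CCCCCCCCC[C@]1(O[Si](CC)(CC)CC)C=CC(=O)CC1
F4 | step 5 | (4R,6R)-4-[(Z)-heptadec-10-enyl]-6-hydroxy-4-(triethylsilyloxy)cyclohex-2-en-1-one | CCCCCC/C=C\CCCCCCCCC[C@]1(O[Si](CC)(CC)CC)C=CC(=O)[C@H](O)C1
F5 | step 5 | (4R,6S)-6-(chloroacetoxy)-4-[(Z)-heptadec-10-enyl]-4-(triethylsilyloxy)cyclohex-2-en-1-one | CCCCCC/C=C\CCCCCCCCC[C@]1(O[Si](CC)(CC)CC)C=CC(=O)[C@@H](OC(=O)CCl)C1
F6 | step 5 | (4R,6S)-4-[(Z)-heptadec-10-enyl]-6-hydroxy-4-(triethylsilyloxy)cyclohex-2-en-1-one | CCCCCC/C=C\CCCCCCCCC[C@]1(O[Si](CC)(CC)CC)C=CC(=O)[C@@H](O)C1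
F7 | step 7 | (1S,5R)-3,3-di-tert-butyl-5-[(Z)-heptadec-10-enyl]-8,8-dimethoxy-2,4-dioxa-3-silabicyclo[3.3.1]non-6-ene | CCCCCC/C=C\CCCCCCCCC[C@]1(O[Si]2(C(C)(C)C)C(C)(C)C)C=CC(OC)(OC)[C@@H](O2)C1
F8 | step 7 | (1S,5R)-3,3-di-tert-butyl-5-[(Z)-heptadec-10-enyl]-2,4-dioxa-3-silabicyclo[3.3.1]non-6-en-8-one | CCCCCC/C=C\CCCCCCCCC[C@]1(O[Si]2(C(C)(C)C)C(C)(C)C)C=CC(=O)[C@@H](O2)C1
F9 | step 2 | (10-hydroxydecyl)triphenylphosphonium bromide | OCCCCCCCCCC[P+](c1ccccc1)(c1ccccc1)c1ccccc1.[Br-]
F10 | step 2 | (Z)-heptadec-10-en-1-ol | CCCCCC/C=C\CCCCCCCCCO
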